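**Plan**

1. Retrosynthesis: both quinone carbonyls are traced back to a para-oxygenated phenol (C4=O to ArOH, C1=O to ArOMe), then the ring–chain bond C6–C1′ is cut. The six-membered ring is not built; it comes intact from 3,4-dimethoxyphenol.
2. Enabling feature (quinone numbering): C1=O lies between C2(OMe) and C6(C17H35), and C4=O lies between two CH (C3, C5). If C1 is held as an sp3 dimethyl ketal (two C–O bonds that are not in the target), C4=O is the only acceptor left, and its β-carbon on the unsubstituted side is C6. In free 2-methoxy-1,4-benzoquinone the more electrophilic C1=O would instead be expected to send a nucleophile to C5.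
3. Forward order: dearomatise 3,4-dimethoxyphenol to the quinone monoketal (step 1), join the C17 chain at C6 by copper-catalysed 1,4-addition (step 2), re-aromatise by loss of MeOH (step 3), oxidatively demethylate to the quinone (step 4).
4. Stereochemistry: the target has no stereocentre. The one sp3 centre made in step 2 is racemic and is erased in step 3.

Key step: step 2

Assumption: the target SMILES has no stereocentre and no stereogenic double bond, so the compound is achiral and "single enantiomer" is read as the single constitution drawn.

Numbering note: in dienone 2, C1 is the carbonyl (future quinone C4), C3 carries OMe (future C2), C4 is the ketal carbon (future C1) and C5 is the site of attack (future C6).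

**Step 1**
Reactants: 1 3,4-dimethoxyphenol
Product: 2 3,4,4-trimethoxycyclohexa-2,5-dien-1-one
Conditions: PhI(OAc)2 (1.1 equiv), MeOH, 0 °C; NaHCO3 work-up
Reagents that add atoms: methanol, CO
Why: Oxidative dearomatisation of a 4-methoxyphenol by a λ3-iodane in methanol (quinone monoketal formation); the aryloxy-iodane loses PhI and MeOH is captured at the para carbon, which is stabilised by its own OMe, and no stereocentre is formed.

**Step 2**
Reactants: 2 3,4,4-trimethoxycyclohexa-2,5-dien-1-one; 3 1-bromoheptadecane
Product: 6 rac-5-heptadecyl-3,4,4-trimethoxycyclohex-2-en-1-one, via heptadecylmagnesium bromide 4 (not isolated), via TMS dienol ether 5 (not isolated)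
Conditions: 3, Mg, THF, 40 °C; then CuBr·SMe2 (10 mol%), 2, TMSCl (2 equiv), THF, −78 → −40 °C; aq. NH4Cl; then K2CO3 (cat.), MeOH, 0 °C
Reagents that add atoms: magnesium, [Mg] (retained only in 4); chlorotrimethylsilane, C[Si](C)(C)Cl (retained only in 5)
Why: Heptadecylmagnesium bromide transmetalates to a catalytic organocopper(I) species that forms a π-complex with the C5=C6 enone of 2, and TMSCl traps the β-cuprio enolate as the silyl dienol ether and drives C5–C1′ reductive elimination. The closest known reaction type is the TMSCl-accelerated copper-catalysed 1,4-addition of Grignard reagents to cyclohexenones, together with cuprate additions to quinone monoketals and to 3-methoxy-4,4-disubstituted cyclohexa-2,5-dienones. No ring is closed; the new stereocentre C5 is formed without control (racemate) and is destroyed in step 3. Three selectivities are needed: site (C5 over C3), mode (1,4 over 1,2) and survival of the ketal. C3 is the fully substituted, methoxy-donated β-carbon of a vinylogous ester and should be far less electrophilic than the unsubstituted C5, while low temperature, catalytic copper and TMSCl should suppress carbonyl attack and electron-transfer loss of methoxide. Because C4 is an sp3 ketal carbon, the only carbonyl that can accept charge is C1 (the future quinone C4=O), so the chain must enter at C5, the future quinone C6.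

**Step 3**
Reactants: 6 rac-5-heptadecyl-3,4,4-trimethoxycyclohex-2-en-1-one
Product: 7 5-heptadecyl-3,4-dimethoxyphenol
Conditions: CSA (10 mol%), PhMe, 60 °C
Reagents that add atoms: none
Why: Acid-catalysed enolisation and E1-type loss of methanol from the C4 ketal with removal of H-5, driven by aromatisation (the usual fate of quinone-monoketal conjugate adducts, in sum a formal meta-alkylation of phenol 1); the C5 stereocentre disappears.

**Step 4**
Reactants: 7 5-heptadecyl-3,4-dimethoxyphenol
Product: 8 2-heptadecyl-6-methoxycyclohexa-2,5-diene-1,4-dione (target)
Conditions: PhI(OAc)2 (1.1 equiv), MeCN/THF/H2O, 0 °C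
Reagents that add atoms: water, O
Why: Oxidative demethylation of a 4-methoxyphenol to the para-quinone by a λ3-iodane in aqueous solvent; water should attack the methoxy-bearing para carbon of the oxidised phenol and the hemiketal collapses with loss of MeOH, while the 3-OMe (a vinylogous ester in the product) and the saturated chain are inert.

**Compound list**

1 | 3,4-dimethoxyphenol | COc1ccc(O)cc1OC | starting material
2 | 3,4,4-trimethoxycyclohexa-2,5-dien-1-one | COC1=CC(=O)C=CC1(OC)OC | intermediate
3 | 1-bromoheptadecane | CCCCCCCCCCCCCCCCCBr | starting material
4 | heptadecylmagnesium bromide | CCCCCCCCCCCCCCCCC[Mg]Br | intermediate (not isolated)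
5 | [(5-heptadecyl-3,4,4-trimethoxycyclohexa-1,3-dien-1-yl)oxy]trimethylsilane, racemic | CCCCCCCCCCCCCCCCCC1C=C(O[Si](C)(C)C)C=C(OC)C1(OC)OC | intermediate (not isolated)
6 | rac-5-heptadecyl-3,4,4-trimethoxycyclohex-2-en-1-one | CCCCCCCCCCCCCCCCCC1CC(=O)C=C(OC)C1(OC)OC | intermediate
7 | 5-heptadecyl-3,4-dimethoxyphenol | CCCCCCCCCCCCCCCCCc1cc(O)cc(OC)c1OC | intermediate
8 | 2-heptadecyl-6-methoxycyclohexa-2,5-diene-1,4-dione | CCCCCCCCCCCCCCCCCC1=CC(=O)C=C(OC)C1=O | target

**Count**

Total steps: 4. Longest linear sequence: 4 steps (1 → 2 → 6 → 7 → 8); bromide 3 enters in step 2.

**Steps most likely to fail, with fallbacks**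

Step 2. The organometallic may add to the carbonyl (1,2-addition), may transfer an electron to the dienone so that methoxide is lost and the aromatic phenol returns, or may add sluggishly next to the quaternary ketal carbon. The fallback sets out from 2 and comes back at 6, and replaces the organocopper nucleophile by a neutral nucleophilic alkyl radical from a different building block. Commercial stearic acid would be condensed with N-hydroxyphthalimide (DIC, DMAP cat., CH2Cl2) to 1,3-dioxoisoindolin-2-yl octadecanoate F1. F1 would then be fragmented in the presence of 2 under reductive photoredox conditions (Ru(bpy)3Cl2, Hantzsch ester, i-Pr2NEt, CH2Cl2, blue LED). The heptadecyl radical released on decarboxylation should add to the same unsubstituted enone terminus C5 (Giese addition), and hydrogen-atom transfer to the α-keto radical would give 6.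

Step 3. Instead of a clean elimination of methanol, adventitious water may hydrolyse the ketal or the vinylogous ester, giving mixtures at the hydroquinone oxidation level. The fallback sets out from 6 and comes back at 8, and takes the hydrolytic branch on purpose. Aqueous acid (1 M HCl, THF, rt) should cleave the ketal to the ene-1,4-dione, which tautomerises to 2-heptadecyl-6-methoxybenzene-1,4-diol F2. Oxidation of the crude material with FeCl3 or Ag2O would give 8 directly. Ceric ammonium nitrate could be used instead, since it would also convert any co-formed 7.

Step 4. Water may attack an ortho position of the oxidised phenol, the product quinone may be over-oxidised, or the lipophilic phenol may couple with the quinone in the partly aqueous medium. The fallback sets out from 7 and comes back at 8, and separates oxidation from quinone release. Constant-current anodic oxidation of 7 in methanol (LiClO4, graphite anode, undivided cell, 0 °C) should give the isolable monoketal 3-heptadecyl-4,4,5-trimethoxycyclohexa-2,5-dien-1-one F3 under non-aqueous conditions. Mild non-oxidative hydrolysis (aqueous oxalic acid, acetone, rt) would then liberate 8.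

**Further compounds**

F1 | step 2 | 1,3-dioxoisoindolin-2-yl octadecanoate | CCCCCCCCCCCCCCCCCC(=O)ON1C(=O)c2ccccc2C1=O
F2 | step 3 | 2-heptadecyl-6-methoxybenzene-1,4-diol | CCCCCCCCCCCCCCCCCc1cc(O)cc(OC)c1O
F3 | step 4 | 3-heptadecyl-4,4,5-trimethoxycyclohexa-2,5-dien-1-one | CCCCCCCCCCCCCCCCCC1=CC(=O)C=C(OC)C1(OC)OC
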